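## Analysis of the target

Target 20 is a dihydroflavonol, a 2,3-dihydro-4H-chromen-4-one. Ring A carries hydroxyl groups at C5 and C6 and a methoxy group at C7; ring C carries a methoxy group at C3 and the ketone at C4; C2 bears ring B, a 3-hydroxy-4,5-dimethoxyphenyl group. The only stereocentres are the adjacent C2 and C3, both R, so the aryl group and the C3 methoxy group are trans. Two features are fragile: the C5/C6 catechol is easily oxidised to an ortho-quinone, and C3–H lies α to the C4 carbonyl with O1 as a phenoxide leaving group β to it, so base opens ring C to a chalcone and erases C2. Seven oxygen substituents must be told apart: four methyl ethers (C3, C7, C4', C5') and three free hydroxyls (C5, C6, C3'). The difficulty is therefore absolute control of C2 and C3 in a ring that tolerates no base once the ketone is present, together with release of exactly three hydroxyls. The strategy rests on one observation: with C4 reduced to a methylene, the C2–C3 unit is a trans-2-aryl-3-oxygenated chroman, which is what syn addition of H to C2 and OH to C3 across the C2=C3 enol ether bond of an achiral 2-aryl-4H-chromene delivers. Two further properties make this usable: C4 is benzylic to a ring A whose O1, C5–O and C7–O lie ortho and para to C4a, so it can be oxidised late, and the C4 carbonyl then singles out the peri C5 methyl ether by chelation, which lets ring A come from a symmetrical 3,5-dimethoxy precursor.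

## Retrosynthetic reasoning

**20 ⇒ 19 ⇒ 18 (O–C bonds of protecting groups).** The C5 hydroxyl of 20 is traced to a methyl ether in 19, because a Lewis acid held between the C4 carbonyl and the peri C5 oxygen can remove that one methyl group and no other. The C6 and C3' hydroxyls are traced to benzyl ethers in 18, removed by hydrogenolysis before the catechol is exposed. What is gained is a ring A with identical methyl ethers at C5 and C7 for the whole route.

**18 ⇒ 17 ⇒ 16 (the C4 oxygen).** The ketone is taken back to the alcohol 17 and then to the C4 methylene of 16. With C4 as CH2 there is no enolisable position and no path for β-elimination of O1, so C2 and C3 are safe in all earlier operations. The forward reactions must abstract hydride from C4 (the cation is stabilised by O1 and the C5 and C7 methoxy groups), trap the cation with an oxygen nucleophile, and oxidise the alcohol without base.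

**16 ⇒ 15 (O–CH3 at C3).** The C3 methyl ether is cut to the alcohol 15. At the flavan stage an alkoxide at C3 is harmless, which would not be true after the ketone is in place.

**15 ⇒ 13 (C3–O and C2–H, the key disconnection).** Removing the C3 hydroxyl and the C2 hydrogen gives the flat, achiral 4H-chromene 13. This is the place to cut because both stereocentres then arise in one step: the relative configuration follows from syn addition and the absolute configuration from the reagent. Cuts at O1–C2 or C2–C3 would need both centres built in an acyclic precursor and carried through a ring closure. The forward reaction must place boron on C3 and must select one face of the alkene.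

**13 ⇒ 11 (O1–C2).** The enol ether is opened to the phenol ketone 11. The forward step is a cyclodehydration through the hemiketal 12, and the double bond can only form between C2 and C3 because C4 is already a methylene.

**11 ⇒ 10 ⇒ 5 + 9 (C3–C4).** Removing the two hydrogens added to C3 and C4 gives the chalcone 10, which is split at its C=C bond into the ring A aldehyde 5 (C4) and the ring B methyl ketone 9 (C2 and C3). This is the most convergent split and joins two halves of similar size by an aldol condensation.

**5 ⇒ 4 ⇒ 2 ⇒ 1 (ring A).** The C4–C4a bond is cut by an ortho-formylation of the phenol 4, whose two ortho positions are equivalent and whose para position is blocked. The phenol oxygen (later O1) comes from an aryl migration on the aldehyde 2, the benzyl ether of 1.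

**9 ⇒ 8 ⇒ 7 ⇒ 6 (ring B).** The methyl ketone is cut at its C–CH3 bond to the aldehyde 7 by way of the carbinol 8; 7 is the benzyl ether of 6.

## Alternatives that were turned down

**Alternative 1: closure of ring C through a ring A ortho-quinone.**
- Disconnection: O1–C8a. The precursor is the open-chain catechol ketone A1, (2R,3R)-3-[3-(benzyloxy)-4,5-dimethoxyphenyl]-1-(2,3-dihydroxy-4-methoxyphenyl)-3-hydroxy-2-methoxypropan-1-one.
- Key step: Ag2O (monovalent silver) would oxidise A1 to the ortho-quinone A2. The C2 hydroxyl would add in a 6-endo conjugate fashion to C8a, and tautomerisation would give the dihydroflavonol A3, one hydrogenolysis short of target 20.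
- For it: the C4 carbonyl and the free 5,6-catechol are present from the start, so there is no C4 oxidation and no late demethylation; the C2–O bond is not broken, so the carbinol configuration is kept. On steps after the key step (one against five) it is clearly stronger.
- Against it: A1 must already hold both stereocentres as an α-methoxy-β-hydroxy ketone, which is prone to retro-aldol cleavage and dehydration, and this on the basic surface of Ag2O. The 3-acyl ortho-quinone A2 is a short-lived, strongly electrophilic species that can also be attacked at C8 or intermolecularly. The product A3 is a more electron-rich catechol than A1 and should be oxidised further.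
- Comparison: the chosen route spends more steps after its key step, but each acts on a robust intermediate, and its stereocentres come from a reaction whose relative configuration is fixed by mechanism.

**Alternative 2: three-component oxonium ylide aldol.**
- Disconnection: C2–C3 and C3–O. Components are the diazoketone A4, methanol A5 and the ring B aldehyde 7.
- Key step: Rh2(OAc)4 (divalent rhodium) with a chiral BINOL-derived phosphoric acid would give the carbenoid of A4, then the oxonium ylide with A5, which would be trapped by 7 to give the aldol A6.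
- For it: it is the most convergent plan. It forms the C–C bond, the C3 methyl ether and both stereocentres in one step, with the ketone in place and no separate methylation. On step economy it is stronger than the chosen route.
- Against it: the carbenoid from A4 is an acceptor-only ketocarbenoid flanked by two ortho substituents. For such species the 1,2-proton shift to the simple O–H insertion product, Wolff rearrangement and attack on an ortho ether oxygen compete with trapping, and 7 is an electron-rich, weak electrophile. The carbinol carbon of A6 has the configuration opposite to C2 of 20, so ring closure after desilylation needs an SN2 displacement with inversion at an electron-rich benzylic alcohol next to an enolisable ketone; ionisation and elimination threaten both centres. The C5 methyl ether must still be cleaved at the end, as in the chosen route.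
- Comparison: two steps of uncertain stereochemical outcome stand against one reagent-controlled syn addition.

**Alternative 3: rhodium carbenoid C–H insertion into a benzylic ether.**
- Disconnection: C2–C3. The precursor is the diazoketone A7, in which ring B is attached as a benzyl ether on the future O1.
- Key step: Rh2(PTTL)4 (divalent rhodium; enantiomer as required for the 2S product) would generate the carbenoid at C3, which would insert into a benzylic C–H bond of the O1–CH2 group to close ring C and give the flavanone A8.
- For it: assembly is very short, since ring B enters as a simple benzyl ether and the ring and the C–C bond form in one catalytic step with the ketone in place. It is stronger than the chosen route in the number of steps to the bicyclic core.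
- Against it: only C2 is set. The insertion forms a six-membered ring from an acceptor-only carbenoid and competes with ylide formation at the neighbouring ether oxygen followed by a 1,2-benzyl shift, with insertion into the methyl group of the other ortho ether, and with addition to ring B. The C3 oxygen must then be introduced by enol or enolate chemistry on a flavanone, which opens by β-elimination of the phenoxide and racemises C2, and the resulting α-hydroxy ketone must be O-methylated.
- Comparison: the chosen route creates C2 and C3 together and introduces the carbonyl only after both are fixed.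

Key step: step 10

Assumption: the sense of induction of IpcBH2 is taken from 1-arylcycloalkenes, so the reagent made from (+)-α-pinene is expected to give (2R,3S)-15; if the flavene responds in the opposite sense, the reagent from (−)-α-pinene is used in the same way.

## Route

Step 1
Reactants: 1 syringaldehyde
Product: 2 4-(benzyloxy)-3,5-dimethoxybenzaldehyde
Conditions: BnBr, K2CO3, DMF, 60 °C
Reagents that add atoms: benzyl bromide BrCc1ccccc1
Why: Williamson etherification of the phenoxide with a reactive benzylic bromide; the aldehyde is inert to K2CO3.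

Step 2
Reactants: 2 4-(benzyloxy)-3,5-dimethoxybenzaldehyde
Product: 4 4-(benzyloxy)-3,5-dimethoxyphenol, via aryl formate 3 (not isolated)
Conditions: mCPBA, CH2Cl2, 0 °C to rt; aq. NaHCO3 wash; then K2CO3 (cat.), MeOH, rt
Reagents that add atoms: 3-chloroperoxybenzoic acid OOC(=O)c1cccc(Cl)c1
Why: Baeyer–Villiger (Dakin-type) oxidation in which the electron-rich trialkoxyaryl group migrates in preference to hydride; the formate 3 is cleaved by mild methanolysis that leaves the benzyl ether alone.

Step 3
Reactants: 4 4-(benzyloxy)-3,5-dimethoxyphenol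
Product: 5 3-(benzyloxy)-6-hydroxy-2,4-dimethoxybenzaldehyde
Conditions: MgCl2, Et3N, (CH2O)n, MeCN, reflux; then 1 M HCl
Reagents that add atoms: paraformaldehyde (as formaldehyde) C=O
Why: Magnesium-mediated ortho-formylation (Casnati–Skattebøl): the magnesium phenoxide delivers formaldehyde to the ortho carbon and a second formaldehyde oxidises the resulting benzylic alkoxide. The two ortho positions of 4 are equivalent and the para position is blocked, so only one aldehyde can form.

Step 4
Reactants: 6 3-hydroxy-4,5-dimethoxybenzaldehyde
Product: 7 3-(benzyloxy)-4,5-dimethoxybenzaldehyde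
Conditions: BnBr, K2CO3, DMF, 60 °C
Reagents that add atoms: benzyl bromide BrCc1ccccc1
Why: Williamson etherification, as in step 1.

Step 5
Reactants: 7 3-(benzyloxy)-4,5-dimethoxybenzaldehyde
Product: 8 1-[3-(benzyloxy)-4,5-dimethoxyphenyl]ethan-1-ol (racemic)
Conditions: MeMgBr, THF, 0 °C; then aq. NH4Cl
Reagents that add atoms: methylmagnesium bromide C[Mg]Br
Why: Grignard addition to an aryl aldehyde; the new carbinol centre needs no control because it is oxidised in the next step.

Step 6
Reactants: 8 1-[3-(benzyloxy)-4,5-dimethoxyphenyl]ethan-1-ol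
Product: 9 1-[3-(benzyloxy)-4,5-dimethoxyphenyl]ethan-1-one
Conditions: MnO2 (activated, excess), CH2Cl2, rt
Reagents that add atoms: none
Why: Oxidation of a benzylic alcohol with activated MnO2 under neutral, heterogeneous conditions; the benzyl and methyl ethers are untouched.

Step 7
Reactants: 5 3-(benzyloxy)-6-hydroxy-2,4-dimethoxybenzaldehyde; 9 1-[3-(benzyloxy)-4,5-dimethoxyphenyl]ethan-1-one
Product: 10 (2E)-3-[3-(benzyloxy)-6-hydroxy-2,4-dimethoxyphenyl]-1-[3-(benzyloxy)-4,5-dimethoxyphenyl]prop-2-en-1-one
Conditions: KOH (50% aq.), EtOH, rt to 40 °C; then AcOH to pH 6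
Reagents that add atoms: none
Why: Claisen–Schmidt condensation: the enolate of 9 adds to the non-enolisable aldehyde 5 and E1cB dehydration gives the E enone. The phenoxide of 5 slows the addition but does not block it, and neutralisation without strong acid avoids closure to a flavylium salt.

Step 8
Reactants: 10 (2E)-3-[3-(benzyloxy)-6-hydroxy-2,4-dimethoxyphenyl]-1-[3-(benzyloxy)-4,5-dimethoxyphenyl]prop-2-en-1-one
Product: 11 3-[3-(benzyloxy)-6-hydroxy-2,4-dimethoxyphenyl]-1-[3-(benzyloxy)-4,5-dimethoxyphenyl]propan-1-one
Conditions: H2 (3 atm), RhCl(PPh3)3 (cat.), THF/EtOH, 40 °C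
Reagents that add atoms: none
Why: Homogeneous hydrogenation with RhCl(PPh3)3 saturates the disubstituted enone C=C and does not cleave aryl benzyl ethers or reduce the aryl ketone.

Step 9
Reactants: 11 3-[3-(benzyloxy)-6-hydroxy-2,4-dimethoxyphenyl]-1-[3-(benzyloxy)-4,5-dimethoxyphenyl]propan-1-one
Product: 13 6-(benzyloxy)-2-[3-(benzyloxy)-4,5-dimethoxyphenyl]-5,7-dimethoxy-4H-chromene, via cyclic hemiketal 12 (not isolated)
Conditions: PPTS (cat.), toluene, reflux, Dean–Stark; Et3N quench, filtration through basic alumina, used at once
Reagents that add atoms: none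
Why: Acid-catalysed cyclodehydration: the phenol adds to the ketone to give the 2-hydroxyflavan 12, which loses water through the 2-aryl oxocarbenium ion and a C3 proton. Azeotropic removal of water drives the equilibrium, and the alkene can only be C2=C3 because C4 is a methylene.

Step 10
Reactants: 13 6-(benzyloxy)-2-[3-(benzyloxy)-4,5-dimethoxyphenyl]-5,7-dimethoxy-4H-chromene
Product: 15 (2R,3S)-6-(benzyloxy)-2-[3-(benzyloxy)-4,5-dimethoxyphenyl]-5,7-dimethoxy-3,4-dihydro-2H-chromen-3-ol, via organoborane 14 (not isolated)
Conditions: IpcBH2 from (+)-α-pinene [released from (IpcBH2)2·TMEDA with BF3·OEt2, THF, rt, filtered], THF, −25 °C; then 3 M NaOH, 30% H2O2, 0 °C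
Reagents that add atoms: hydrogen peroxide OO
Why: Asymmetric hydroboration–oxidation with monoisopinocampheylborane. The B–H bond adds across C2=C3 of 13 in a concerted four-centre syn fashion; boron bonds to C3, the β-carbon of the enol ether and the only alkene carbon bearing hydrogen, and hydride goes to C2, so enol ether polarity and substitution both fix the regiochemistry and give borane 14. Alkaline H2O2 then replaces boron by oxygen through a 1,2-shift of C3 from boron to oxygen with retention, so the C3 hydroxyl ends up cis to the new C2 hydrogen and trans to the aryl group; the relative configuration is thus set by the mechanism. The absolute configuration of both new stereocentres, C2 and C3, is set by the isopinocampheyl group, which makes the two faces of the flat achiral alkene diastereotopic in the transition state. The closest known reactions are the hydroboration of 1-arylcycloalkenes and of cyclic enol ethers with isopinocampheylboranes and the racemic hydroboration–oxidation of flav-2-enes to 2,3-trans-flavan-3-ols; the reagent from (+)-α-pinene converts 1-arylcycloalkenes into (1S,2R)-trans-2-arylcycloalkanols, an arrangement that maps onto (2R,3S)-15 when the ring CH2 next to the aryl-bearing carbon is replaced by O1. No ring is closed. The step needs face selectivity, which is the task of the reagent, and it needs the β-aryloxyborane 14 to survive until oxidation, which a BF3-free reagent solution, low temperature and a cold peroxide work-up should secure; crystallisation of 15 is available to raise the optical purity.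

Step 11
Reactants: 15 (2R,3S)-6-(benzyloxy)-2-[3-(benzyloxy)-4,5-dimethoxyphenyl]-5,7-dimethoxy-3,4-dihydro-2H-chromen-3-ol
Product: 16 (2R,3S)-6-(benzyloxy)-2-[3-(benzyloxy)-4,5-dimethoxyphenyl]-3,5,7-trimethoxy-3,4-dihydro-2H-chromene
Conditions: NaH, MeI, THF, 0 °C to rt
Reagents that add atoms: iodomethane CI
Why: Williamson O-methylation of the secondary alkoxide; at the flavan stage nothing in the molecule is base-sensitive and neither stereocentre is touched.

Step 12
Reactants: 16 (2R,3S)-6-(benzyloxy)-2-[3-(benzyloxy)-4,5-dimethoxyphenyl]-3,5,7-trimethoxy-3,4-dihydro-2H-chromene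
Product: 17 (2R,3S)-6-(benzyloxy)-2-[3-(benzyloxy)-4,5-dimethoxyphenyl]-3,5,7-trimethoxy-3,4-dihydro-2H-chromen-4-ol (C4 epimers)
Conditions: DDQ, CH2Cl2/H2O (18:1), 0 °C to rt
Reagents that add atoms: water O
Why: DDQ benzylic oxidation: hydride abstraction from C4 gives a cation stabilised by O1 and by the C5 and C7 methoxy groups, and water captures it. The C4 configuration is of no consequence because the next step removes it, and C2 and C3 are not involved.

Step 13
Reactants: 17 (2R,3S)-6-(benzyloxy)-2-[3-(benzyloxy)-4,5-dimethoxyphenyl]-3,5,7-trimethoxy-3,4-dihydro-2H-chromen-4-ol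
Product: 18 (2R,3R)-6-(benzyloxy)-2-[3-(benzyloxy)-4,5-dimethoxyphenyl]-3,5,7-trimethoxy-2,3-dihydro-4H-chromen-4-one
Conditions: Dess–Martin periodinane, CH2Cl2, 0 °C to rt
Reagents that add atoms: none
Why: Dess–Martin oxidation of the benzylic alcohol under non-basic conditions, so C3 is not epimerised and ring C is not opened; the change of the C3 descriptor from S to R is only a change of priorities.

Step 14
Reactants: 18 (2R,3R)-6-(benzyloxy)-2-[3-(benzyloxy)-4,5-dimethoxyphenyl]-3,5,7-trimethoxy-2,3-dihydro-4H-chromen-4-one
Product: 19 (2R,3R)-6-hydroxy-2-(3-hydroxy-4,5-dimethoxyphenyl)-3,5,7-trimethoxy-2,3-dihydro-4H-chromen-4-one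
Conditions: H2 (1 atm), Pd/C (10%), EtOAc/MeOH, rt
Reagents that add atoms: none
Why: Hydrogenolysis of two aryl benzyl ethers over Pd/C; the electron-rich aryl ketone, the methyl ethers and the neutral, base-free stereocentres should persist at 1 atm and rt.

Step 15
Reactants: 19 (2R,3R)-6-hydroxy-2-(3-hydroxy-4,5-dimethoxyphenyl)-3,5,7-trimethoxy-2,3-dihydro-4H-chromen-4-one
Product: 20 (2R,3R)-5,6-dihydroxy-2-(3-hydroxy-4,5-dimethoxyphenyl)-3,7-dimethoxy-2,3-dihydro-4H-chromen-4-one
Conditions: BCl3 (1 M in CH2Cl2), CH2Cl2, −78 to 0 °C; then ice-water, work-up under Ar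
Reagents that add atoms: none
Why: Chelation-controlled demethylation: BCl3 binds the C4 carbonyl and the peri C5 methoxy oxygen in a six-membered chelate and chloride removes that methyl group. BCl3 alone is too weak to cleave the four unchelated methyl ethers at 0 °C.

## Compound list

1 | syringaldehyde (4-hydroxy-3,5-dimethoxybenzaldehyde) | COc1cc(C=O)cc(OC)c1O | starting material
2 | 4-(benzyloxy)-3,5-dimethoxybenzaldehyde | COc1cc(C=O)cc(OC)c1OCc1ccccc1 | intermediate
3 | 4-(benzyloxy)-3,5-dimethoxyphenyl formate | COc1cc(OC=O)cc(OC)c1OCc1ccccc1 | intermediate (not isolated)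
4 | 4-(benzyloxy)-3,5-dimethoxyphenol | COc1cc(O)cc(OC)c1OCc1ccccc1 | intermediate
5 | 3-(benzyloxy)-6-hydroxy-2,4-dimethoxybenzaldehyde | COc1cc(O)c(C=O)c(OC)c1OCc1ccccc1 | intermediate
6 | 3-hydroxy-4,5-dimethoxybenzaldehyde | COc1cc(C=O)cc(O)c1OC | starting material
7 | 3-(benzyloxy)-4,5-dimethoxybenzaldehyde | COc1cc(C=O)cc(OCc2ccccc2)c1OC | intermediate
8 | 1-[3-(benzyloxy)-4,5-dimethoxyphenyl]ethan-1-ol (racemic) | COc1cc(C(C)O)cc(OCc2ccccc2)c1OC | intermediate
9 | 1-[3-(benzyloxy)-4,5-dimethoxyphenyl]ethan-1-one | COc1cc(C(C)=O)cc(OCc2ccccc2)c1OC | intermediate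
10 | (2E)-3-[3-(benzyloxy)-6-hydroxy-2,4-dimethoxyphenyl]-1-[3-(benzyloxy)-4,5-dimethoxyphenyl]prop-2-en-1-one | COc1cc(O)c(/C=C/C(=O)c2cc(OCc3ccccc3)c(OC)c(OC)c2)c(OC)c1OCc1ccccc1 | intermediate
11 | 3-[3-(benzyloxy)-6-hydroxy-2,4-dimethoxyphenyl]-1-[3-(benzyloxy)-4,5-dimethoxyphenyl]propan-1-one | COc1cc(O)c(CCC(=O)c2cc(OCc3ccccc3)c(OC)c(OC)c2)c(OC)c1OCc1ccccc1 | intermediate
12 | 6-(benzyloxy)-2-[3-(benzyloxy)-4,5-dimethoxyphenyl]-5,7-dimethoxy-3,4-dihydro-2H-chromen-2-ol (racemic) | COc1cc2OC(O)(c3cc(OCc4ccccc4)c(OC)c(OC)c3)CCc2c(OC)c1OCc1ccccc1 | intermediate (not isolated)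
13 | 6-(benzyloxy)-2-[3-(benzyloxy)-4,5-dimethoxyphenyl]-5,7-dimethoxy-4H-chromene | COc1cc2c(c(OC)c1OCc3ccccc3)CC=C(c4cc(OCc5ccccc5)c(OC)c(OC)c4)O2 | intermediate
14 | [(2S,3S)-6-(benzyloxy)-2-[3-(benzyloxy)-4,5-dimethoxyphenyl]-5,7-dimethoxy-3,4-dihydro-2H-chromen-3-yl](isopinocampheyl)borane (same spatial arrangement as 15; descriptors differ because boron ranks below carbon) | COc1cc2c(c(OC)c1OCc3ccccc3)C[C@H](B[C@@H]6C[C@@H]7C[C@H]([C@H]6C)C7(C)C)[C@@H](c4cc(OCc5ccccc5)c(OC)c(OC)c4)O2 | intermediate (not isolated)
15 | (2R,3S)-6-(benzyloxy)-2-[3-(benzyloxy)-4,5-dimethoxyphenyl]-5,7-dimethoxy-3,4-dihydro-2H-chromen-3-ol | COc1cc2c(c(OC)c1OCc3ccccc3)C[C@H](O)[C@@H](c4cc(OCc5ccccc5)c(OC)c(OC)c4)O2 | intermediate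
16 | (2R,3S)-6-(benzyloxy)-2-[3-(benzyloxy)-4,5-dimethoxyphenyl]-3,5,7-trimethoxy-3,4-dihydro-2H-chromene | COc1cc2c(c(OC)c1OCc3ccccc3)C[C@H](OC)[C@@H](c4cc(OCc5ccccc5)c(OC)c(OC)c4)O2 | intermediate
17 | (2R,3S)-6-(benzyloxy)-2-[3-(benzyloxy)-4,5-dimethoxyphenyl]-3,5,7-trimethoxy-3,4-dihydro-2H-chromen-4-ol (C4 epimers) | COc1cc2c(c(OC)c1OCc3ccccc3)C(O)[C@H](OC)[C@@H](c4cc(OCc5ccccc5)c(OC)c(OC)c4)O2 | intermediate
18 | (2R,3R)-6-(benzyloxy)-2-[3-(benzyloxy)-4,5-dimethoxyphenyl]-3,5,7-trimethoxy-2,3-dihydro-4H-chromen-4-one | COc1cc2c(c(OC)c1OCc3ccccc3)C(=O)[C@H](OC)[C@@H](c4cc(OCc5ccccc5)c(OC)c(OC)c4)O2 | intermediate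
19 | (2R,3R)-6-hydroxy-2-(3-hydroxy-4,5-dimethoxyphenyl)-3,5,7-trimethoxy-2,3-dihydro-4H-chromen-4-one | COc1cc2c(c(OC)c1O)C(=O)[C@H](OC)[C@@H](c1cc(O)c(OC)c(OC)c1)O2 | intermediate
20 | (2R,3R)-5,6-dihydroxy-2-(3-hydroxy-4,5-dimethoxyphenyl)-3,7-dimethoxy-2,3-dihydro-4H-chromen-4-one | COc1cc2c(c(O)c1O)C(=O)[C@H](OC)[C@@H](c1cc(O)c(OC)c(OC)c1)O2 | target

## Step count and least certain steps

Total step count: 15. Longest linear sequence: 12 steps (steps 1–3 followed by 7–15, or equally steps 4–6 followed by 7–15).

**Step 10 (key step).** What may go wrong: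
- Poor facial selectivity, because a benzo-fused enol ether with a large 2-aryl group may not follow the 1-arylcycloalkene model.
- Slow addition to the hindered alkene, with displacement of α-pinene from the reagent and a less selective borane taking over.
- β-Elimination of the β-aryloxyborane with opening of ring C.
- Hydrolysis of the enol ether by residual BF3.

Fallback: set out from 13 and use BH3·SMe2 followed by NaOH/H2O2, which gives the trans alcohol as the racemate, that is 15 together with its (2S,3R) enantiomer F1. Esterification with (S)-2-methoxy-2-phenylacetic acid (DCC, DMAP) would give the (S)-O-methylmandelate ester F2 of 15 and the diastereomeric ester F3 of F1, separable by chromatography or crystallisation. Hydrolysis of F2 with LiOH comes back to the route at 15.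

**Step 7.** What may go wrong: slow or incomplete condensation, because the aldehyde reacts as its electron-rich phenoxide, with self-condensation of 9 taking over. Fallback: set out from 5 and protect the phenol with MOMCl/i-Pr2NEt to give the methoxymethyl ether F4. The Claisen–Schmidt condensation of F4 with 9 would give the protected chalcone F5, hydrogenation as in step 8 the protected dihydrochalcone F6, and HCl in MeOH removes the acetal to come back at 11.

**Step 9.** What may go wrong: acid-promoted disproportionation of the 4H-chromene (hydride transfer between the oxocarbenium ion and C4 of a second molecule), re-hydration, and autoxidation at C4 on handling. Fallback: set out from 10 and close the ring with HBF4·OEt2 in AcOH to the flavylium tetrafluoroborate F7. Hydride addition at C4 with NaBH4 in MeCN at low temperature comes back at 13 and replaces steps 8 and 9. The risk of that variant is competing hydride addition at C2.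

**Step 12.** What may go wrong: loss of the C3 proton from the C4 cation followed by further oxidation to a flavylium ion (which destroys both stereocentres), attack of the cation by the free C8 position of a second molecule, and oxidation of a benzyl ether. Fallback: set out from 16 and acetoxylate C4 with Pb(OAc)4 (tetravalent lead) in benzene to the C4 acetate F8. Methanolysis with K2CO3/MeOH comes back at 17.

**Step 15.** What may go wrong: over-demethylation, since the aryloxyboron species formed from the free C6 and C3' hydroxyls can activate the neighbouring C7 and C4' methyl ethers and the C3 methoxy group can chelate with the ketone; Lewis-acid opening of ring C; and air oxidation of the catechol. Fallback: set out from 18, before the phenols are unmasked, and cleave the chelated C5 methyl ether with MgI2·OEt2 in toluene to the 5-hydroxy dibenzyl ether F9. Hydrogenolysis (H2, Pd/C) then comes back at 20.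

## Further compounds

F1 | step 10 | (2S,3R)-6-(benzyloxy)-2-[3-(benzyloxy)-4,5-dimethoxyphenyl]-5,7-dimethoxy-3,4-dihydro-2H-chromen-3-ol | COc1cc2c(c(OC)c1OCc3ccccc3)C[C@@H](O)[C@H](c4cc(OCc5ccccc5)c(OC)c(OC)c4)O2
F2 | step 10 | (2R,3S)-6-(benzyloxy)-2-[3-(benzyloxy)-4,5-dimethoxyphenyl]-5,7-dimethoxy-3,4-dihydro-2H-chromen-3-yl (2S)-2-methoxy-2-phenylacetate | COc1cc2c(c(OC)c1OCc3ccccc3)C[C@H](OC(=O)[C@@H](OC)c6ccccc6)[C@@H](c4cc(OCc5ccccc5)c(OC)c(OC)c4)O2
F3 | step 10 | (2S,3R)-6-(benzyloxy)-2-[3-(benzyloxy)-4,5-dimethoxyphenyl]-5,7-dimethoxy-3,4-dihydro-2H-chromen-3-yl (2S)-2-methoxy-2-phenylacetate | COc1cc2c(c(OC)c1OCc3ccccc3)C[C@@H](OC(=O)[C@@H](OC)c6ccccc6)[C@H](c4cc(OCc5ccccc5)c(OC)c(OC)c4)O2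
F4 | step 7 | 3-(benzyloxy)-2,4-dimethoxy-6-(methoxymethoxy)benzaldehyde | COCOc1cc(OC)c(OCc2ccccc2)c(OC)c1C=O
F5 | step 7 | (2E)-3-[3-(benzyloxy)-2,4-dimethoxy-6-(methoxymethoxy)phenyl]-1-[3-(benzyloxy)-4,5-dimethoxyphenyl]prop-2-en-1-one | COCOc1cc(OC)c(OCc2ccccc2)c(OC)c1/C=C/C(=O)c1cc(OCc2ccccc2)c(OC)c(OC)c1
F6 | step 7 | 3-[3-(benzyloxy)-2,4-dimethoxy-6-(methoxymethoxy)phenyl]-1-[3-(benzyloxy)-4,5-dimethoxyphenyl]propan-1-one | COCOc1cc(OC)c(OCc2ccccc2)c(OC)c1CCC(=O)c1cc(OCc2ccccc2)c(OC)c(OC)c1
F7 | step 9 | 6-(benzyloxy)-2-[3-(benzyloxy)-4,5-dimethoxyphenyl]-5,7-dimethoxychromenylium tetrafluoroborate | COc1cc2[o+]c(-c3cc(OCc4ccccc4)c(OC)c(OC)c3)ccc2c(OC)c1OCc1ccccc1.F[B-](F)(F)F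
F8 | step 12 | (2R,3R)-6-(benzyloxy)-2-[3-(benzyloxy)-4,5-dimethoxyphenyl]-3,5,7-trimethoxy-3,4-dihydro-2H-chromen-4-yl acetate (C4 epimers) | COc1cc2c(c(OC)c1OCc3ccccc3)C(OC(C)=O)[C@H](OC)[C@@H](c4cc(OCc5ccccc5)c(OC)c(OC)c4)O2
F9 | step 15 | (2R,3R)-6-(benzyloxy)-2-[3-(benzyloxy)-4,5-dimethoxyphenyl]-5-hydroxy-3,7-dimethoxy-2,3-dihydro-4H-chromen-4-one | COc1cc2c(c(O)c1OCc3ccccc3)C(=O)[C@H](OC)[C@@H](c4cc(OCc5ccccc5)c(OC)c(OC)c4)O2
A1 | alternative 1 | (2R,3R)-3-[3-(benzyloxy)-4,5-dimethoxyphenyl]-1-(2,3-dihydroxy-4-methoxyphenyl)-3-hydroxy-2-methoxypropan-1-one | COc1ccc(c(O)c1O)C(=O)[C@H](OC)[C@@H](c1cc(OCc2ccccc2)c(OC)c(OC)c1)O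
A2 | alternative 1 | 3-[(2R,3R)-3-[3-(benzyloxy)-4,5-dimethoxyphenyl]-3-hydroxy-2-methoxypropanoyl]-6-methoxycyclohexa-3,5-diene-1,2-dione | COC1=CC=C(C(=O)C1=O)C(=O)[C@H](OC)[C@@H](c1cc(OCc2ccccc2)c(OC)c(OC)c1)O
A3 | alternative 1 | (2R,3R)-2-[3-(benzyloxy)-4,5-dimethoxyphenyl]-5,6-dihydroxy-3,7-dimethoxy-2,3-dihydro-4H-chromen-4-one | COc1cc2c(c(O)c1O)C(=O)[C@H](OC)[C@@H](c1cc(OCc3ccccc3)c(OC)c(OC)c1)O2
A4 | alternative 2 | 1-[3-(benzyloxy)-2,4-dimethoxy-6-(triisopropylsilyloxy)phenyl]-2-diazoethan-1-one | COc1cc(O[Si](C(C)C)(C(C)C)C(C)C)c(c(OC)c1OCc2ccccc2)C(=O)C=[N+]=[N-]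
A5 | alternative 2 | methanol | CO
A6 | alternative 2 | (2R,3S)-1-[3-(benzyloxy)-2,4-dimethoxy-6-(triisopropylsilyloxy)phenyl]-3-[3-(benzyloxy)-4,5-dimethoxyphenyl]-3-hydroxy-2-methoxypropan-1-one | COc1cc(O[Si](C(C)C)(C(C)C)C(C)C)c(c(OC)c1OCc2ccccc2)C(=O)[C@H](OC)[C@H](c3cc(OCc4ccccc4)c(OC)c(OC)c3)O
A7 | alternative 3 | 1-[3-(benzyloxy)-6-{[3-(benzyloxy)-4,5-dimethoxyphenyl]methoxy}-2,4-dimethoxyphenyl]-2-diazoethan-1-one | COc1cc(OCc2cc(OCc3ccccc3)c(OC)c(OC)c2)c(c(OC)c1OCc4ccccc4)C(=O)C=[N+]=[N-]
A8 | alternative 3 | (2S)-6-(benzyloxy)-2-[3-(benzyloxy)-4,5-dimethoxyphenyl]-5,7-dimethoxy-2,3-dihydro-4H-chromen-4-one | COc1cc2c(c(OC)c1OCc3ccccc3)C(=O)C[C@@H](c4cc(OCc5ccccc5)c(OC)c(OC)c4)O2
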